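**Plan**
- Retrosynthetic cuts, in order: (i) the quinone oxidation level, back to the 1,2,4-trimethoxyarene 11; (ii) the C6–C7 bond of the henicosyl chain (C1 = carbon on the ring), giving two carboxylic acids, 7 (ring + C1–C6 + CO2H) and palmitic acid 8 (C7–C21 + CO2H); (iii) the ring–C1 bond, giving quinone 2 and monomethyl suberate 3; (iv) quinone 2 back to phenol 1.
- Forward: the only ring is the quinone, made by oxidation of phenol 1 (no ring construction). A (CH2)6CO2Me tether is put on its free C6–H by decarboxylative radical alkylation. The ring is then parked as a hydroquinone trimethyl ether, the C15 block is joined by a Ni-electrocatalytic doubly decarboxylative C(sp3)–C(sp3) coupling of the two acids, and CAN returns the quinone.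
- Enabling features: the C21 chain is unbranched and unfunctionalised, so the C6–C7 bond lies between two primary CH2 carbons that are each the α-carbon of an accessible acid (two like-polarity partners united through radicals). Ring carbon C6 of 2-methoxy-5-methyl-1,4-benzoquinone (β-carbon of the C4=O/C5(Me)=C6 enone, the CH not deactivated by the OMe donor) accepts the tether radical. The para C1/C4 oxygens allow reversible masking as aryl methyl ethers.
- Stereochemistry: none; the target has no stereocentre and no stereogenic double bond.

Key step: step 5

Assumption: compounds 1, 3 and 8 are bought; the target is achiral, so no stereocontrol is needed.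

**Step 1**
Reactants: 1 2-methoxy-5-methylphenol
Product: 2 2-methoxy-5-methyl-1,4-benzoquinone
Conditions: (KSO3)2NO (2.5 equiv), KH2PO4, H2O/acetone, 0 °C to rt
Reagents that add atoms: potassium nitrosodisulfonate (Fremy's salt), [K+].[K+].[O]N(S(=O)(=O)[O-])S(=O)(=O)[O-]
Why: Teuber oxidation; the phenoxyl radical should be trapped by a second nitroxyl radical at the free para carbon, and loss of imidodisulfonate should give the para-quinone.

**Step 2**
Reactants: 2 2-methoxy-5-methyl-1,4-benzoquinone; 3 8-methoxy-8-oxooctanoic acid (monomethyl suberate, 1.5 equiv)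
Product: 4 methyl 7-(5-methoxy-2-methyl-3,6-dioxocyclohexa-1,4-dien-1-yl)heptanoate
Conditions: AgNO3 (0.2 equiv), (NH4)2S2O8 (1.5 equiv, slow addition), MeCN/H2O, 65–70 °C
Reagents that add atoms: none
Why: Minisci-type silver/persulfate decarboxylative radical alkylation of a quinone; the nucleophilic 6-(methoxycarbonyl)hexyl radical should add at C6 (β-carbon of the C4 enone) and not at C3, which is the electron-rich α-carbon of the vinylogous ester, and the adduct radical is re-oxidised to the quinone.

**Step 3**
Reactants: 4 methyl 7-(5-methoxy-2-methyl-3,6-dioxocyclohexa-1,4-dien-1-yl)heptanoate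
Product: 6 methyl 7-(2,3,5-trimethoxy-6-methylphenyl)heptanoate, via hydroquinone ester 5 (not isolated)
Conditions: Na2S2O4, EtOAc/H2O, rt; then Me2SO4, K2CO3, acetone, reflux, N2
Reagents that add atoms: dimethyl sulfate, COS(=O)(=O)OC
Why: reductive methylation; dithionite reduces the quinone to the hydroquinone and Williamson O-methylation of both phenols under mild carbonate base, with the methyl ester untouched, should lock the ring at the reduced level needed for step 5.

**Step 4**
Reactants: 6 methyl 7-(2,3,5-trimethoxy-6-methylphenyl)heptanoate
Product: 7 7-(2,3,5-trimethoxy-6-methylphenyl)heptanoic acid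
Conditions: LiOH·H2O, THF/MeOH/H2O, rt; then 1 M HCl
Reagents that add atoms: lithium hydroxide, [Li+].[OH-]
Why: ester saponification (BAc2); the aryl methyl ethers are inert to hydroxide, which the methoxyquinone of 4 would not have been.

**Step 5**
Reactants: 7 7-(2,3,5-trimethoxy-6-methylphenyl)heptanoic acid; 8 hexadecanoic acid (palmitic acid, 3 equiv)
Product: 11 1-henicosyl-2,3,5-trimethoxy-6-methylbenzene, via palmitate NHPI ester 9 (not isolated), via arylheptanoate NHPI ester 10 (not isolated)
Conditions: N-hydroxyphthalimide, DIC, DMAP (cat.), THF, rt; then NiCl2·6H2O (20 mol%), 2,2':6',2''-terpyridine (20 mol%), AgNO3 (0.3 equiv), NaI, DMF, Mg(+)/RVC(−), constant current, ca. 2.5 F/mol, rt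
Reagents that add atoms: none
Why: Both acids are converted in the flask into the N-acyloxyphthalimides 9 and 10; cathodically generated low-valent Ni–terpyridine transfers an electron to each ester, which fragments to CO2, phthalimide anion and a primary alkyl radical, and the two alkyl groups are joined by reductive elimination from a dialkylnickel(III) species while the Mg anode is consumed. The closest known reaction type is the Ni-electrocatalytic doubly decarboxylative C(sp3)–C(sp3) cross-coupling of redox-active esters on a silver-nanoparticle-coated cathode, which covers primary/primary pairs. No ring is closed and no stereocentre is formed. The step needs cross- over homo-coupling, which two nearly identical primary radicals cannot provide intrinsically; it is secured statistically by the threefold excess of cheap 8, whose homodimer triacontane is a hydrocarbon that should elute well ahead of 11. It also needs the ring to stay out of the chemistry, which is secured by carrying it as the 1,2,4-trimethoxybenzene: this is inert to the reducing medium, is no radical acceptor and cannot oxidise low-valent nickel, as the quinone would.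

**Step 6**
Reactants: 11 1-henicosyl-2,3,5-trimethoxy-6-methylbenzene
Product: 12 3-henicosyl-5-methoxy-2-methyl-1,4-benzoquinone (target)
Conditions: (NH4)2Ce(NO3)6 (2.5–3 equiv), MeCN/THF/H2O, 0 °C
Reagents that add atoms: water, O
Why: CAN oxidative demethylation; the arene radical cation is attacked by water at the para pair of methoxy-bearing carbons, two molecules of methanol are lost and the third methoxy group should remain as the vinylogous ester of the para-quinone.

**Compound list**
1 | 2-methoxy-5-methylphenol | COc1ccc(C)cc1O | starting material
2 | 2-methoxy-5-methyl-1,4-benzoquinone | COC1=CC(=O)C(C)=CC1=O | intermediate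
3 | 8-methoxy-8-oxooctanoic acid (monomethyl suberate) | COC(=O)CCCCCCC(=O)O | starting material
4 | methyl 7-(5-methoxy-2-methyl-3,6-dioxocyclohexa-1,4-dien-1-yl)heptanoate | COC(=O)CCCCCCC1=C(C)C(=O)C=C(OC)C1=O | intermediate
5 | methyl 7-(2,5-dihydroxy-3-methoxy-6-methylphenyl)heptanoate (formed in the flask, not isolated) | COC(=O)CCCCCCc1c(C)c(O)cc(OC)c1O | intermediate
6 | methyl 7-(2,3,5-trimethoxy-6-methylphenyl)heptanoate | COC(=O)CCCCCCc1c(C)c(OC)cc(OC)c1OC | intermediate
7 | 7-(2,3,5-trimethoxy-6-methylphenyl)heptanoic acid | OC(=O)CCCCCCc1c(C)c(OC)cc(OC)c1OC | intermediate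
8 | hexadecanoic acid (palmitic acid) | CCCCCCCCCCCCCCCC(=O)O | starting material
9 | 1,3-dioxoisoindolin-2-yl hexadecanoate (formed in the flask, not isolated) | CCCCCCCCCCCCCCCC(=O)ON1C(=O)c2ccccc2C1=O | intermediate
10 | 1,3-dioxoisoindolin-2-yl 7-(2,3,5-trimethoxy-6-methylphenyl)heptanoate (formed in the flask, not isolated) | COc1cc(OC)c(C)c(CCCCCCC(=O)ON2C(=O)c3ccccc3C2=O)c1OC | intermediate
11 | 1-henicosyl-2,3,5-trimethoxy-6-methylbenzene | CCCCCCCCCCCCCCCCCCCCCc1c(C)c(OC)cc(OC)c1OC | intermediate
12 | 3-henicosyl-5-methoxy-2-methyl-1,4-benzoquinone | CCCCCCCCCCCCCCCCCCCCCC1=C(C)C(=O)C=C(OC)C1=O | target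

**Step count:** 6 steps in total; longest linear sequence 6 steps (1 → 12).

**Steps most likely to fail**

1. Step 5. Homocoupling of each radical with itself, together with reductive protodecarboxylation and alkene formation, may leave only a small cross-coupled share. Fallback, from 7 back to 11: acid 7 is esterified with N-hydroxyphthalimide/DIC (CH2Cl2, rt) and ester 10 is isolated. Bought 1-bromopentadecane is converted with Mg (THF) into pentadecylmagnesium bromide F1, and ZnCl2 (0.5 equiv) turns this into dipentadecylzinc F2. A Ni-catalysed decarboxylative Negishi alkyl–alkyl coupling of 10 with F2 (NiCl2·glyme, 4,4'-di-tert-butyl-2,2'-bipyridine, THF/DMF, rt) should then form the same C6–C7 bond from one electrophile and one nucleophile, without a statistical partner, and give 11.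

2. Step 2. The radical may also attack the other ring CH (C3, next to the methoxy group) or alkylate twice, and the regioisomers may be hard to separate. Fallback, from 1 back to 6, with the position fixed by a sigmatropic shift instead of by radical polarity: phenol 1 is O-allylated (allyl bromide, K2CO3, acetone) to 2-(allyloxy)-1-methoxy-4-methylbenzene F3. Aromatic Claisen rearrangement (N,N-diethylaniline, 190 °C) can deliver the allyl group only to the single free ortho carbon and should give 2-allyl-6-methoxy-3-methylphenol F4. Teuber oxidation (Fremy's salt, KH2PO4) should give 3-allyl-5-methoxy-2-methyl-1,4-benzoquinone F5. Dithionite reduction to 2-allyl-6-methoxy-3-methylbenzene-1,4-diol F6 (not isolated) and methylation (Me2SO4, K2CO3, acetone) should give 1-allyl-2,3,5-trimethoxy-6-methylbenzene F7. Cross-metathesis with excess methyl hex-5-enoate (Grubbs II, CH2Cl2, 40 °C) should give methyl (E)-7-(2,3,5-trimethoxy-6-methylphenyl)hept-5-enoate F8 (the E/Z ratio is of no consequence), and hydrogenation (H2, Pd/C, EtOAc) returns to 6.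

3. Step 6. Oxidation may run along the vicinal pair of methoxy groups (ortho-quinone formation), the radical cation may couple to a biaryl at the free ring CH, and the waxy substrate may mix poorly with the aqueous oxidant. Fallback, from 11 back to 12, replacing oxidative demethylation by deprotection and re-methylation: BBr3 (CH2Cl2, −78 °C to rt) should cleave all three ethers to 6-henicosyl-5-methylbenzene-1,2,4-triol F9. Aeration on work-up (or FeCl3) should oxidise this to 3-henicosyl-5-hydroxy-2-methyl-1,4-benzoquinone F10. This vinylogous acid is then methylated under equilibrating Fischer-type conditions (MeOH, cat. H2SO4, reflux), which should favour the para-quinone methyl ether 12.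

**Further compounds**
F1 | step 5 | pentadecylmagnesium bromide | CCCCCCCCCCCCCCC[Mg]Br
F2 | step 5 | dipentadecylzinc | CCCCCCCCCCCCCCC[Zn]CCCCCCCCCCCCCCC
F3 | step 2 | 2-(allyloxy)-1-methoxy-4-methylbenzene | C=CCOc1cc(C)ccc1OC
F4 | step 2 | 2-allyl-6-methoxy-3-methylphenol | C=CCc1c(C)ccc(OC)c1O
F5 | step 2 | 3-allyl-5-methoxy-2-methyl-1,4-benzoquinone | C=CCC1=C(C)C(=O)C=C(OC)C1=O
F6 | step 2 | 2-allyl-6-methoxy-3-methylbenzene-1,4-diol | C=CCc1c(C)c(O)cc(OC)c1O
F7 | step 2 | 1-allyl-2,3,5-trimethoxy-6-methylbenzene | C=CCc1c(C)c(OC)cc(OC)c1OC
F8 | step 2 | methyl (E)-7-(2,3,5-trimethoxy-6-methylphenyl)hept-5-enoate | COC(=O)CCC/C=C/Cc1c(C)c(OC)cc(OC)c1OC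
F9 | step 6 | 6-henicosyl-5-methylbenzene-1,2,4-triol | CCCCCCCCCCCCCCCCCCCCCc1c(C)c(O)cc(O)c1O
F10 | step 6 | 3-henicosyl-5-hydroxy-2-methyl-1,4-benzoquinone | CCCCCCCCCCCCCCCCCCCCCC1=C(C)C(=O)C=C(O)C1=O
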